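**Retrosynthetic overview**

1. The target is guibourtinidol-(4α→6)-afzelechin (upper unit rings A/B/C, lower unit rings D/E/F with primed atoms); six O-benzyl ethers and a C8' bromide are removed in one final hydrogenolysis, and the C3 hydroxyl comes from a C3–boron bond by oxidation with retention.
2. The strategy rests on ring C (O1–C2–C3–C4): the C4 methine lies between ring A, which carries O1 ortho and the C7 oxygen para to it, and C6' of ring D, so the unit is an o-hydroxybenzhydryl group and a latent o-quinone methide. Cutting O1–C2 and C3–C4 leaves that methide and an E-styrylboronate.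
3. The benzhydrol is made from the 6-formyl-8-bromo derivative of perbenzylated afzelechin and the C,O-dilithio derivative of 5-benzyloxy-2-bromophenol. No O-silyl group is used, because an ortho-lithiated aryl silyl ether would undergo a retro-Brook shift and the alkoxide adduct would take over the silyl group and expel silanolate.
4. The C8' bromide is kept to the end: it directs formylation to C6', blocks the only other nucleophilic site of ring D against arylation by the quinone methide, and leaves with the benzyl groups.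
5. Ring order: D/E/F come from (+)-afzelechin, ring A from 4-bromoresorcinol, ring B from 1-(benzyloxy)-4-ethynylbenzene; ring C is formed last, in step 8.

Key step: step 8

Assumption: the antipode of the phosphoric acid that gives the 4S adduct is used; which one that is must be settled by running both.

**Route**

Step 1
Reactants: 1 (+)-afzelechin
Product: 2 5,7,4'-tri-O-benzylafzelechin
Conditions: BnBr (3.3 equiv), K2CO3 (4 equiv), DMF, 0 °C → rt
Reagents that add atoms: benzyl bromide BrCc1ccccc1
Why: Williamson etherification of the three phenols with a base too weak to ionise the secondary 3-OH, so C2 and C3 are untouched.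

Step 2
Reactants: 2 5,7,4'-tri-O-benzylafzelechin
Product: 3 3,5,7,4'-tetra-O-benzylafzelechin
Conditions: NaH (1.5 equiv), BnBr (1.3 equiv), Bu4NI (cat.), THF/DMF, 0 °C → rt
Reagents that add atoms: benzyl bromide BrCc1ccccc1
Why: Williamson etherification of the secondary alkoxide, safe for C2 because with all phenols capped no quinone-methide ring opening is possible.

Step 3
Reactants: 3 3,5,7,4'-tetra-O-benzylafzelechin
Product: 4 8-bromo-3,5,7,4'-tetra-O-benzylafzelechin
Conditions: NBS (1.0 equiv), CH2Cl2, −78 → 0 °C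
Reagents that add atoms: N-bromosuccinimide O=C1CCC(=O)N1Br
Why: Electrophilic aromatic bromination of ring D, the most electron-rich arene, which in per-O-benzylated flavan-3-ols takes one equivalent of NBS at C8' in preference to C6'.

Step 4
Reactants: 4 8-bromo-3,5,7,4'-tetra-O-benzylafzelechin
Product: 6 8-bromo-3,5,7,4'-tetra-O-benzylafzelechin-6-carbaldehyde, via aryl iminium chloride 5 (not isolated)
Conditions: POCl3 (3 equiv), DMF, 0 → 70 °C; then aq NaOAc, rt
Reagents that add atoms: N,N-dimethylformamide CN(C)C=O; water O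
Why: Vilsmeier–Haack formylation at C6', the only free position of the trioxygenated ring D once C8' is blocked, while ring E and the benzyl rings are too electron-poor to react.

Step 5
Reactants: 7 4-bromoresorcinol
Product: 9 5-(benzyloxy)-2-bromophenol, via disodium 4-bromoresorcinolate 8 (not isolated)
Conditions: NaH (2.2 equiv), DMF, 0 °C; BnBr (1.0 equiv), 0 °C → rt; 1 M HCl; chromatography
Reagents that add atoms: benzyl bromide BrCc1ccccc1
Why: Williamson etherification of the dianion, in which the oxygen para to bromine is the more basic and less hindered nucleophile, so monobenzylation should occur mainly there, with the regioisomer and the bis-ether removed on silica.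

Step 6
Reactants: 9 5-(benzyloxy)-2-bromophenol; 6 8-bromo-3,5,7,4'-tetra-O-benzylafzelechin-6-carbaldehyde
Product: 11 (4-benzyloxy-2-hydroxyphenyl)(8-bromo-3,5,7,4'-tetra-O-benzylafzelechin-6-yl)methanol as carbinol epimers, via lithium 5-(benzyloxy)-2-lithiophenolate 10 (not isolated)
Conditions: 9 (2.0 equiv), n-BuLi (4.0 equiv), THF, −78 → −20 °C; then 6 (1.0 equiv), −78 °C; aq NH4Cl; Et3N-washed silica
Reagents that add atoms: none
Why: Deprotonation then bromine–lithium exchange gives a C,O-dilithio reagent whose aryllithium should add 1,2 to the aldehyde at −78 °C faster than it exchanges with the hindered C8' bromide, and the carbinol centre may form as both epimers because it becomes trigonal in step 8.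

Step 7
Reactants: 12 1-(benzyloxy)-4-ethynylbenzene
Product: 13 (E)-2-(4-benzyloxystyryl)boronic acid pinacol ester
Conditions: pinacolborane (1.2 equiv), Cp2ZrHCl (5 mol %), Et3N (10 mol %), neat, 60 °C
Reagents that add atoms: pinacolborane [H]B1OC(C)(C)C(C)(C)O1
Why: Zirconocene-catalysed syn-hydroboration of a terminal alkyne places boron on the terminal carbon and gives only the E-alkenylboronate.

Step 8
Reactants: 11 (4-benzyloxy-2-hydroxyphenyl)(8-bromo-3,5,7,4'-tetra-O-benzylafzelechin-6-yl)methanol; 13 (E)-2-(4-benzyloxystyryl)boronic acid pinacol ester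
Product: 15 hexa-O-benzyl-8'-bromo dimer with a pinacolboryl group at C3 and 2,3-trans-3,4-trans ring C, via o-quinone methide 14 (not isolated)
Conditions: 13 (2.5 equiv), 3,3'-bis(2,4,6-triisopropylphenyl)-1,1'-binaphthyl-2,2'-diyl hydrogen phosphate (10 mol %, antipode giving 15), 5 Å MS, toluene, −20 °C → rt
Reagents that add atoms: none
Why: Proposed new method: the phosphoric acid protonates the benzhydrol, water leaves, and the E-configured o-quinone methide 14 stays hydrogen-bonded through its carbonyl oxygen to the acid, whose triisopropylphenyl walls shield one face of C4; the boron-bearing carbon of 13, the nucleophilic terminus because the 4-benzyloxyphenyl donor and the boryl acceptor polarise the alkene in the same sense, bonds to C4 while charge builds at the benzylic carbon, which O1 captures in an asynchronous concerted inverse-demand [4+2] closure forming O1–C2 and C3–C4 and thereby the six-membered ring C. The closest known reaction is the Brønsted-acid-catalysed hetero-Diels–Alder of o-quinone methides generated from o-hydroxybenzhydrols with styrenes; an alkenylboronate as the 2π partner and a methide carbon bearing a 2,6-dialkoxyaryl group are the untested elements. C2/C3 trans follows from suprafacial addition to the E-alkene, C2/C4 cis from endo placement of the 4-benzyloxyphenyl group over the E-methide (the all-equatorial arrangement, which a stepwise cation–phenol collapse would also favour), and the absolute sense at C4 from the chiral acid, since the stereocentres of ring F are too remote to bias the planar methide; a mismatched fraction would be a diastereomer and should separate on silica. The step needs ring closure to win over transfer of the alkenyl group from boron with loss of boron, which the non-exchanging, weakly Lewis-acidic pinacol ester is chosen to suppress, and over arylation of the methide by a second molecule, which the C8' bromide prevents by occupying the only other nucleophilic position of ring D. Molecular sieves take up the water so that neither the boronate nor the methide is hydrolysed.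

Step 9
Reactants: 15 hexa-O-benzyl-8'-bromo dimer with a pinacolboryl group at C3
Product: 17 hexa-O-benzyl-8'-bromo-guibourtinidol-(4α→6)-afzelechin with free 3-OH, via C3 borate ester 16 (not isolated)
Conditions: NaBO3·4H2O (6 equiv), THF/H2O 1:1, rt
Reagents that add atoms: sodium perborate (in solution sodium hydroperoxytrihydroxyborate) [Na+].OO[B-](O)(O)O
Why: Boronate oxidation proceeds by 1,2-migration of C3 from boron to peroxide oxygen with retention, so the 3-OH inherits the 2,3-trans-3,4-trans arrangement, and the benzyl ethers and the aryl bromide are inert to the mild base.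

Step 10
Reactants: 17 hexa-O-benzyl-8'-bromo-guibourtinidol-(4α→6)-afzelechin
Product: 18 guibourtinidol-(4α→6)-afzelechin (CNP0325116.1)
Conditions: H2 (1 atm), Pd(OH)2/C (20 wt %), NaOAc (1.5 equiv), THF/MeOH 1:1, rt
Reagents that add atoms: none
Why: Heterogeneous hydrogenolysis cleaves the six O-benzyl bonds and the aryl C–Br bond in one operation, the acetate buffer taking up HBr so that the acid-labile C4–C6' and C2–O1 bonds are not ionised and no stereocentre is touched.

**Compound list**

1 | (+)-afzelechin, (2R,3S) | Oc1cc(O)c2C[C@H](O)[C@@H](c3ccc(O)cc3)Oc2c1 | starting material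
2 | 5,7,4'-tri-O-benzylafzelechin, (2R,3S) | C(c5ccccc5)Oc1cc(OCc6ccccc6)c2C[C@H](O)[C@@H](c3ccc(OCc7ccccc7)cc3)Oc2c1 | intermediate
3 | 3,5,7,4'-tetra-O-benzylafzelechin, (2R,3S) | C(c5ccccc5)Oc1cc(OCc6ccccc6)c2C[C@H](OCc8ccccc8)[C@@H](c3ccc(OCc7ccccc7)cc3)Oc2c1 | intermediate
4 | 8-bromo-3,5,7,4'-tetra-O-benzylafzelechin, (2R,3S) | C(c5ccccc5)Oc1cc(OCc6ccccc6)c2C[C@H](OCc8ccccc8)[C@@H](c3ccc(OCc7ccccc7)cc3)Oc2c1Br | intermediate
5 | C6-(dimethyliminio)methyl derivative of 4, chloride salt | C(c5ccccc5)Oc1c(C=[N+](C)C)c(OCc6ccccc6)c2C[C@H](OCc8ccccc8)[C@@H](c3ccc(OCc7ccccc7)cc3)Oc2c1Br.[Cl-] | intermediate (not isolated)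
6 | 8-bromo-3,5,7,4'-tetra-O-benzylafzelechin-6-carbaldehyde, (2R,3S) | C(c5ccccc5)Oc1c(C=O)c(OCc6ccccc6)c2C[C@H](OCc8ccccc8)[C@@H](c3ccc(OCc7ccccc7)cc3)Oc2c1Br | intermediate
7 | 4-bromoresorcinol | Oc1ccc(Br)c(O)c1 | starting material
8 | disodium 4-bromobenzene-1,3-diolate | [Na+].[Na+].[O-]c1ccc(Br)c([O-])c1 | intermediate (not isolated)
9 | 5-(benzyloxy)-2-bromophenol | Oc1cc(OCc2ccccc2)ccc1Br | intermediate
10 | lithium 5-(benzyloxy)-2-lithiophenolate | [Li+].[O-]c1cc(OCc2ccccc2)ccc1[Li] | intermediate (not isolated)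
11 | (4-benzyloxy-2-hydroxyphenyl)[(2R,3S)-3,5,7-tris(benzyloxy)-2-(4-benzyloxyphenyl)-8-bromochroman-6-yl]methanol, carbinol epimers | C(c5ccccc5)Oc1c(C(O)c9ccc(OCc4ccccc4)cc9O)c(OCc6ccccc6)c2C[C@H](OCc8ccccc8)[C@@H](c3ccc(OCc7ccccc7)cc3)Oc2c1Br | intermediate
12 | 1-(benzyloxy)-4-ethynylbenzene | C#Cc1ccc(OCc2ccccc2)cc1 | starting material
13 | (E)-2-(4-benzyloxystyryl)boronic acid pinacol ester | CC1(C)OB(/C=C/c2ccc(OCc3ccccc3)cc2)OC1(C)C | intermediate
14 | E-o-quinone methide: 3-(benzyloxy)-6-(arylmethylidene)cyclohexa-2,4-dien-1-one, aryl = C6' of the 8-bromo-tetra-O-benzylafzelechin unit | C(c5ccccc5)Oc1c(/C=C9/C(=O)C=C(OCc4ccccc4)C=C9)c(OCc6ccccc6)c2C[C@H](OCc8ccccc8)[C@@H](c3ccc(OCc7ccccc7)cc3)Oc2c1Br | intermediate (not isolated)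
15 | (2S,3S,4S)-7-(benzyloxy)-2-(4-benzyloxyphenyl)-3-(4,4,5,5-tetramethyl-1,3,2-dioxaborolan-2-yl)-4-[(2R,3S)-3,5,7-tris(benzyloxy)-2-(4-benzyloxyphenyl)-8-bromochroman-6-yl]chromane, 2,3-trans-3,4-trans | c5ccccc5COc1ccc([C@H]2Oc3cc(OCc5ccccc5)ccc3[C@@H](c3c(OCc5ccccc5)c(Br)c4c(c3OCc5ccccc5)C[C@H](OCc5ccccc5)[C@@H](c3ccc(OCc5ccccc5)cc3)O4)[C@@H]2B6OC(C)(C)C(C)(C)O6)cc1 | intermediate
16 | C3 borate ester (C3–O–B pinacolate) of 17, (2R,3S,4S) | c5ccccc5COc1ccc([C@H]2Oc3cc(OCc5ccccc5)ccc3[C@@H](c3c(OCc5ccccc5)c(Br)c4c(c3OCc5ccccc5)C[C@H](OCc5ccccc5)[C@@H](c3ccc(OCc5ccccc5)cc3)O4)[C@@H]2OB6OC(C)(C)C(C)(C)O6)cc1 | intermediate (not isolated)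
17 | (2R,3S,4S)-7-(benzyloxy)-2-(4-benzyloxyphenyl)-4-[(2R,3S)-3,5,7-tris(benzyloxy)-2-(4-benzyloxyphenyl)-8-bromochroman-6-yl]chroman-3-ol | c5ccccc5COc1ccc([C@H]2Oc3cc(OCc5ccccc5)ccc3[C@@H](c3c(OCc5ccccc5)c(Br)c4c(c3OCc5ccccc5)C[C@H](OCc5ccccc5)[C@@H](c3ccc(OCc5ccccc5)cc3)O4)[C@@H]2O)cc1 | intermediate
18 | (2R,3S,4S)-2-(4-hydroxyphenyl)-4-[(2R,3S)-3,5,7-trihydroxy-2-(4-hydroxyphenyl)chroman-6-yl]chromane-3,7-diol | Oc1ccc([C@H]2Oc3cc(O)ccc3[C@@H](c3c(O)cc4c(c3O)C[C@H](O)[C@@H](c3ccc(O)cc3)O4)[C@@H]2O)cc1 | target

**Step count and risks**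

Total steps: 10. Longest linear sequence: 8 (steps 1, 2, 3, 4, 6, 8, 9, 10).

Step 8 (the step proposed as new). The risks are:
- no turnover between a strongly stabilised, doubly ortho-substituted methide and a weakly nucleophilic alkene;
- loss of boron through alkenyl transfer instead of ring closure;
- weak facial control by the catalyst.

Fallback: ring C would be brought in ready-made and the interflavan bond formed by the classical acid-promoted arylation of a flavan-4-yl cation, setting out from bromide 4 and returning at 17. Purchased (2R,3R)-garbanzol F1 would be benzylated on both phenols (BnBr, K2CO3, DMF, rt) to 7,4'-di-O-benzylgarbanzol F2. Reduction with NaBH4 (EtOH/THF, 0 °C) would give the 2,3-trans flavan-3,4-diol F3. F3 would be ionised at C4 with BF3·OEt2 (CH2Cl2, −78 → −20 °C) in the presence of excess 4, whose only free ring D position is C6'. Attack anti to the C3 hydroxyl of the 2,3-trans cation should give mainly the 3,4-trans dimer, which is 17.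

Step 6. The risks are:
- slow addition of the aggregated dilithio reagent to the di-ortho-substituted aldehyde;
- competing bromine–lithium exchange at C8';
- ionisation of the very acid-labile benzhydrol during purification.

Fallback: a protected monolithium reagent with a separate neutral deprotection, setting out from 9 and 6 and returning at 11. Phenol 9 would be allylated (allyl bromide, K2CO3, acetone) to 2-(allyloxy)-4-(benzyloxy)-1-bromobenzene F4. Exchange with n-BuLi (1.0 equiv, THF, −78 °C) would give [2-(allyloxy)-4-(benzyloxy)phenyl]lithium F5. Addition to 6 at −78 °C would give the O-allyl benzhydrol F6. The allyl ether would then be removed under basic conditions that cannot ionise the carbinol (Pd(PPh3)4 cat., K2CO3, MeOH, rt) to give 11.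

Step 4. The risks are:
- incomplete formylation at a position flanked by two benzyloxy groups and deactivated by bromine;
- acid-induced opening of ring F at C2 with epimerisation in hot POCl3/DMF.

Fallback: halogenation followed by halogen–metal exchange, setting out from 4 and returning at 6. Iodination (N-iodosuccinimide, CF3CO2H cat., CH2Cl2/MeCN, 0 °C → rt) would give 8-bromo-6-iodo-3,5,7,4'-tetra-O-benzylafzelechin F7. Selective iodine–magnesium exchange (i-PrMgCl·LiCl, THF, −40 °C) would give the C6' arylmagnesium chloride F8 with the bromide untouched. Quenching with DMF and then aq NH4Cl would give 6.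

**Further compounds**

F1 | step 8 | (2R,3R)-garbanzol (7,4'-dihydroxydihydroflavonol, purchased) | Oc1ccc([C@H]2Oc3cc(O)ccc3C(=O)[C@@H]2O)cc1
F2 | step 8 | (2R,3R)-7-(benzyloxy)-2-(4-benzyloxyphenyl)-3-hydroxychroman-4-one | c5ccccc5COc1ccc([C@H]2Oc3cc(OCc5ccccc5)ccc3C(=O)[C@@H]2O)cc1
F3 | step 8 | (2R,3S)-7-(benzyloxy)-2-(4-benzyloxyphenyl)chromane-3,4-diol, C4 epimers | c5ccccc5COc1ccc([C@H]2Oc3cc(OCc5ccccc5)ccc3C(O)[C@@H]2O)cc1
F4 | step 6 | 2-(allyloxy)-4-(benzyloxy)-1-bromobenzene | C=CCOc1cc(OCc2ccccc2)ccc1Br
F5 | step 6 | [2-(allyloxy)-4-(benzyloxy)phenyl]lithium | C=CCOc1cc(OCc2ccccc2)ccc1[Li]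
F6 | step 6 | [2-(allyloxy)-4-(benzyloxy)phenyl][(2R,3S)-3,5,7-tris(benzyloxy)-2-(4-benzyloxyphenyl)-8-bromochroman-6-yl]methanol, carbinol epimers | C(c5ccccc5)Oc1c(C(O)c9ccc(OCc4ccccc4)cc9OCC=C)c(OCc6ccccc6)c2C[C@H](OCc8ccccc8)[C@@H](c3ccc(OCc7ccccc7)cc3)Oc2c1Br
F7 | step 4 | 8-bromo-6-iodo-3,5,7,4'-tetra-O-benzylafzelechin, (2R,3S) | C(c5ccccc5)Oc1c(I)c(OCc6ccccc6)c2C[C@H](OCc8ccccc8)[C@@H](c3ccc(OCc7ccccc7)cc3)Oc2c1Br
F8 | step 4 | [(2R,3S)-3,5,7-tris(benzyloxy)-2-(4-benzyloxyphenyl)-8-bromochroman-6-yl]magnesium chloride | C(c5ccccc5)Oc1c([Mg]Cl)c(OCc6ccccc6)c2C[C@H](OCc8ccccc8)[C@@H](c3ccc(OCc7ccccc7)cc3)Oc2c1Br
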